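**Plan**

1. Retrosynthesis: after removal of the silyl groups and of the isopropyl group (C4 ketone), the C6–O bond is cut together with the ring size. Inside the seven-membered ring, C6–O is homoallylic to C8=C9 through C7H2 (a cyclohept-3-enyl ester), which is the retron of a cyclopropylcarbinyl ester. C6–C8 is therefore re-joined to give a six-membered ring (C1, C5, C6, C8, C9, C10) carrying a C6–C7–C8 cyclopropane and the aroate on C9.
2. Further cuts: the cyclopropane methylene C7, the C6=C8 bond (metathesis), the C8–C9 bond (Grignard on a Weinreb amide), and the C1–C10 and C5–C6 bonds (conjugate addition–alkylation on a 2-methylcyclopentenone).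
3. Forward: cyclopentane (chiral-pool enone) → trans-fused six-membered ring by ring-closing metathesis → cyclopropane → seven-membered ring by ring expansion with transfer of the aroate from C9 to C6 → C4 isopropyl carbinol → desilylation.
4. Stereochemistry: C4 of the enone controls C5 and then C1; C2 and C9 come from CBS reductions; the C9 hydroxyl directs the cyclopropane to the α face; C6 follows from the cyclopropane by inversion in the key step; the C4 carbinol comes from addition anti to the C5–C6 bond and the angular methyl group.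

Key step: step 12

Remark on numbering: all intermediates keep the atom numbers of the target (C1 angular-methyl carbon, C2 carbinol, C3, C4 isopropyl carbinol, C5 ring-fusion CH, C6 ester carbon, C7, C8 vinyl-methyl carbon, C9, C10); β is the face of the C1 methyl group, α the opposite face.
Assumption: (R)-4-(tert-butyldimethylsilyloxy)cyclopent-2-en-1-one, 2-bromo-N-methoxy-N-methylacetamide, 4-hydroxybenzoic acid, the Grignard reagents and (R)-2-methyl-CBS-oxazaborolidine are taken as commercial.

**Route**

Step 1
Reactants: 1 (R)-4-[(tert-butyldimethylsilyl)oxy]cyclopent-2-en-1-one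
Product: 2 (R)-4-[(tert-butyldimethylsilyl)oxy]-2-iodocyclopent-2-en-1-one
Conditions: I2, pyridine, CH2Cl2, 0 °C → rt
Reagents that add atoms: iodine, II
Why: α-iodination of a cyclic enone by conjugate addition of pyridine, iodination of the enolate and elimination; the C4 stereocentre is not touched.

Step 2
Reactants: 2 (R)-4-[(tert-butyldimethylsilyl)oxy]-2-iodocyclopent-2-en-1-one
Product: 3 (R)-4-[(tert-butyldimethylsilyl)oxy]-2-methylcyclopent-2-en-1-one
Conditions: Me4Sn, Pd2(dba)3 (cat.), AsPh3, CuI, NMP, 60 °C
Reagents that add atoms: tetramethylstannane, C[Sn](C)(C)C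
Why: Stille coupling of an α-iodoenone under neutral conditions, chosen so that the β-silyloxy ketone does not undergo elimination.

Step 3
Reactants: 3 (R)-4-[(tert-butyldimethylsilyl)oxy]-2-methylcyclopent-2-en-1-one
Product: 5 2-[(1R,2R,3R)-3-[(tert-butyldimethylsilyl)oxy]-1-methyl-5-oxo-2-vinylcyclopentyl]-N-methoxy-N-methylacetamide, via magnesium enolate 4 (not isolated)
Conditions: vinylmagnesium bromide, CuBr·SMe2 (cat.), THF, −78 → −40 °C; then BrCH2C(O)N(OMe)Me, HMPA, −40 → 0 °C
Reagents that add atoms: vinylmagnesium bromide, C=C[Mg]Br; 2-bromo-N-methoxy-N-methylacetamide, CON(C)C(=O)CBr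
Why: copper-catalysed conjugate addition followed by alkylation of the regiodefined enolate (three-component coupling), in which the vinyl group should enter C5 anti to the C4 silyloxy group and the bromoacetamide should then alkylate C1 anti to the new vinyl group, giving the quaternary centre with methyl cis to vinyl.

Step 4
Reactants: 5 2-[(1R,2R,3R)-3-[(tert-butyldimethylsilyl)oxy]-1-methyl-5-oxo-2-vinylcyclopentyl]-N-methoxy-N-methylacetamide
Product: 6 2-[(1R,2R,3R,5S)-3-[(tert-butyldimethylsilyl)oxy]-5-hydroxy-1-methyl-2-vinylcyclopentyl]-N-methoxy-N-methylacetamide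
Conditions: (R)-2-methyl-CBS-oxazaborolidine (0.3 equiv), catecholborane, toluene, −78 → −40 °C
Reagents that add atoms: none
Why: Corey–Bakshi–Shibata reduction in which quaternary C1 is the large and the C3 methylene the small group, so that the (R)-catalyst should deliver hydride to the β face (also the face anti to the C4 silyloxy group) and give the (S)-carbinol, i.e. the 2α-hydroxyl, while catecholborane spares the vinyl group and the Weinreb amide.

Step 5
Reactants: 6 2-[(1R,2R,3R,5S)-3-[(tert-butyldimethylsilyl)oxy]-5-hydroxy-1-methyl-2-vinylcyclopentyl]-N-methoxy-N-methylacetamide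
Product: 7 2-[(1R,2R,3R,5S)-3-[(tert-butyldimethylsilyl)oxy]-1-methyl-5-[(triisopropylsilyl)oxy]-2-vinylcyclopentyl]-N-methoxy-N-methylacetamide
Conditions: TIPSOTf, 2,6-lutidine, CH2Cl2, 0 °C → rt
Reagents that add atoms: triisopropylsilyl trifluoromethanesulfonate, CC(C)[Si](OS(=O)(=O)C(F)(F)F)(C(C)C)C(C)C
Why: silylation of the hindered secondary alcohol with a silyl triflate; the TIPS ether is chosen to outlast the later selective removal of the C4 TBS ether.

Step 6
Reactants: 7 2-[(1R,2R,3R,5S)-3-[(tert-butyldimethylsilyl)oxy]-1-methyl-5-[(triisopropylsilyl)oxy]-2-vinylcyclopentyl]-N-methoxy-N-methylacetamide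
Product: 8 1-[(1R,2R,3R,5S)-3-[(tert-butyldimethylsilyl)oxy]-1-methyl-5-[(triisopropylsilyl)oxy]-2-vinylcyclopentyl]-3-methylbut-3-en-2-one
Conditions: isopropenylmagnesium bromide, THF, 0 °C; then pH 7 buffer
Reagents that add atoms: isopropenylmagnesium bromide, CC(=C)[Mg]Br
Why: Weinreb ketone synthesis, in which the stable magnesium chelate stops the addition at the ketone stage and delivers the isopropenyl ketone that carries C8 and its methyl group.

Step 7
Reactants: 8 1-[(1R,2R,3R,5S)-3-[(tert-butyldimethylsilyl)oxy]-1-methyl-5-[(triisopropylsilyl)oxy]-2-vinylcyclopentyl]-3-methylbut-3-en-2-one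
Product: 9 (2S)-1-[(1R,2R,3R,5S)-3-[(tert-butyldimethylsilyl)oxy]-1-methyl-5-[(triisopropylsilyl)oxy]-2-vinylcyclopentyl]-3-methylbut-3-en-2-ol
Conditions: (R)-2-methyl-CBS-oxazaborolidine (0.3 equiv), catecholborane, toluene, −78 °C
Reagents that add atoms: none
Why: Corey–Bakshi–Shibata reduction of an α-substituted enone in which the isopropenyl group is the large group, so that the (R)-catalyst should give the (S)-allylic alcohol, which becomes the 9α-hydroxyl after ring closure.

Step 8
Reactants: 9 (2S)-1-[(1R,2R,3R,5S)-3-[(tert-butyldimethylsilyl)oxy]-1-methyl-5-[(triisopropylsilyl)oxy]-2-vinylcyclopentyl]-3-methylbut-3-en-2-ol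
Product: 10 trans-fused cyclohexenol (cyclopentane C1–C5 fused to the ring C1–C5–C6=C8–C9–C10; 1β-methyl, 5α-H, 8-methyl, 9α-OH, 2α-OTIPS, 4α-OTBS)
Conditions: second-generation Grubbs catalyst (5 mol%), CH2Cl2, 40 °C
Reagents that add atoms: none
Why: ring-closing metathesis of the vinyl and isopropenyl groups closes the six-membered ring as a trans-fused 2-methylcyclohex-2-enol with loss of ethene, without change at any stereocentre.

Step 9
Reactants: 10 trans-fused cyclohexenol
Product: 11 cyclopropylcarbinol (as 10, with a 6α,8α-methylene bridge C7 in place of the C6=C8 double bond; 8β-methyl, 9α-OH)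
Conditions: Et2Zn, CH2I2, CH2Cl2, 0 °C → rt
Reagents that add atoms: diiodomethane, ICI
Why: hydroxyl-directed Simmons–Smith cyclopropanation (Furukawa conditions), in which the zinc alkoxide at C9 delivers the methylene to the α face of C6=C8, syn to the hydroxyl and anti to the axial C1 methyl group; this sets C6 and C8 and leaves the pseudo-equatorial C9–O bond antiperiplanar to the new C6–C8 bond.

Step 10
Reactants: 12 4-hydroxybenzoic acid
Product: 14 4-[(tert-butyldimethylsilyl)oxy]benzoic acid, via bis-silylated ester 13 (not isolated)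
Conditions: TBSCl (2.2 equiv), imidazole, DMF, rt; then AcOH, THF–H2O, rt
Reagents that add atoms: tert-butyldimethylsilyl chloride, C[Si](C)(Cl)C(C)(C)C
Why: exhaustive silylation followed by selective hydrolysis of the labile silyl ester leaves the phenol protected as its TBS ether.

Step 11
Reactants: 11 cyclopropylcarbinol; 14 4-[(tert-butyldimethylsilyl)oxy]benzoic acid
Product: 15 cyclopropylcarbinyl ester (9α-O-[4-(tert-butyldimethylsilyloxy)benzoyl] derivative of 11)
Conditions: DCC, DMAP, CH2Cl2, 0 °C → rt
Reagents that add atoms: none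
Why: Steglich esterification acylates the only free hydroxyl at oxygen, so C9 keeps its configuration.

Step 12
Reactants: 15 cyclopropylcarbinyl ester
Product: 16 hydroazulene ester (trans-fused bicyclo[5.3.0]dec-8-ene; 1β,8-dimethyl, 5α-H, 2α-OTIPS, 4α-OTBS, 6α-O-[4-(tert-butyldimethylsilyloxy)benzoyl])
Conditions: BF3·OEt2 (0.2 equiv), 4 Å molecular sieves, CH2Cl2, −40 → −10 °C; then Et3N
Reagents that add atoms: none
Why: Proposed new method: coordination of BF3 to the ester carbonyl should ionise the pseudo-equatorial C9–O bond with participation of the antiperiplanar C6–C8 cyclopropane bond, giving a bisected cyclopropylcarbinyl/homoallyl cation paired with the aroate, which returns to C6 on the α face, anti to the breaking C6–C8 bond, while C8=C9 forms. The closest known reaction type is the solvolytic cyclopropylcarbinyl-to-homoallyl ring expansion of bicyclo[4.1.0]heptan-2-yl derivatives to cyclohept-3-enyl derivatives, together with the i-steroid rearrangement of 3,5-cyclosteroid 6-esters by internal return; here it is run as a Lewis-acid-catalysed ion-pair transposition of the ester in a non-nucleophilic solvent. No ring is closed by cyclisation: the seven-membered ring (C1, C5, C6, C7, C8, C9, C10) arises from the six-membered ring (C1, C5, C6, C8, C9, C10) by cleavage of the zero-atom bridge C6–C8 of the bicyclo[4.1.0]heptane, so that C7 is inserted between C6 and C8. The only new stereocentre, C6, is set by inversion at the cyclopropane carbon, so the α cyclopropane placed by the C9 hydroxyl in step 9 becomes the 6α ester. The step needs cleavage of the ring-fusion bond C6–C8 and not of C7–C8, which is secured by the antiperiplanar alignment of C9–O with C6–C8 and by the better support of positive charge at secondary C6 than at primary C7. Return of the aroate to C9 or to the tertiary cyclobutyl position C8 gives esters that ionise again under the conditions, whereas the strain-free homoallylic ester 16 does not, so the mixture should drain to 16.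

Step 13
Reactants: 16 hydroazulene ester
Product: 17 4α-alcohol (as 16, with free 4α-OH)
Conditions: aq. HF (48%), MeCN, 0 °C
Reagents that add atoms: none
Why: acidic fluoride should cleave the unhindered secondary alkyl TBS ether faster than the phenolic TBS ether and the hindered C2 TIPS ether; the alcohol is oxidised without delay to forestall 1,3-acyl migration from O6 to the syn O4.

Step 14
Reactants: 17 4α-alcohol
Product: 18 4-ketone (as 16, with C4=O)
Conditions: Dess–Martin periodinane, CH2Cl2, 0 °C → rt
Reagents that add atoms: none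
Why: Dess–Martin oxidation under non-basic conditions should give the β-acyloxy ketone without elimination of the aroate or epimerisation at C5.

Step 15
Reactants: 18 4-ketone
Product: 19 bis-silyl ether of the target (2-O-TIPS, phenol O-TBS; 4β-OH, 4α-isopropyl)
Conditions: iPrMgCl, CeCl3 (anhydrous), THF, −78 °C; then pH 7 buffer
Reagents that add atoms: isopropylmagnesium chloride, CC(C)[Mg]Cl
Why: addition of the weakly basic organocerium reagent is chemoselective for the ketone over the electron-rich aryl ester, and attack on the α face, anti to the adjacent C5–C6 bond and to the angular methyl group, should give the 4β-hydroxy-4α-isopropyl carbinol.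

Step 16
Reactants: 19 bis-silyl ether of the target
Product: 20 target
Conditions: TBAF, THF, 0 → 40 °C; then H2O
Reagents that add atoms: none
Why: fluoride-mediated cleavage of the phenolic TBS ether and of the C2 TIPS ether, to which the benzoate ester, the tertiary alcohol and the trisubstituted alkene should be stable.

**Compound list**

1 | (R)-4-[(tert-butyldimethylsilyl)oxy]cyclopent-2-en-1-one | O=C1C=C[C@H](O[Si](C)(C)C(C)(C)C)C1 | starting material
2 | (R)-4-[(tert-butyldimethylsilyl)oxy]-2-iodocyclopent-2-en-1-one | O=C1C(I)=C[C@H](O[Si](C)(C)C(C)(C)C)C1 | intermediate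
3 | (R)-4-[(tert-butyldimethylsilyl)oxy]-2-methylcyclopent-2-en-1-one | O=C1C(C)=C[C@H](O[Si](C)(C)C(C)(C)C)C1 | intermediate
4 | bromomagnesium enolate of (3R,4R)-4-[(tert-butyldimethylsilyl)oxy]-2-methyl-3-vinylcyclopentan-1-one (C1=C2 enolate, vinyl trans to OTBS) | C=C[C@H]1[C@H](O[Si](C)(C)C(C)(C)C)CC(O[Mg]Br)=C1C | intermediate
5 | 2-[(1R,2R,3R)-3-[(tert-butyldimethylsilyl)oxy]-1-methyl-5-oxo-2-vinylcyclopentyl]-N-methoxy-N-methylacetamide | CON(C)C(=O)C[C@]1(C)[C@@H](C=C)[C@H](O[Si](C)(C)C(C)(C)C)CC1=O | intermediate
6 | 2-[(1R,2R,3R,5S)-3-[(tert-butyldimethylsilyl)oxy]-5-hydroxy-1-methyl-2-vinylcyclopentyl]-N-methoxy-N-methylacetamide | CON(C)C(=O)C[C@]1(C)[C@@H](C=C)[C@H](O[Si](C)(C)C(C)(C)C)C[C@@H]1O | intermediate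
7 | 2-[(1R,2R,3R,5S)-3-[(tert-butyldimethylsilyl)oxy]-1-methyl-5-[(triisopropylsilyl)oxy]-2-vinylcyclopentyl]-N-methoxy-N-methylacetamide | CON(C)C(=O)C[C@]1(C)[C@@H](C=C)[C@H](O[Si](C)(C)C(C)(C)C)C[C@@H]1O[Si](C(C)C)(C(C)C)C(C)C | intermediate
8 | 1-[(1R,2R,3R,5S)-3-[(tert-butyldimethylsilyl)oxy]-1-methyl-5-[(triisopropylsilyl)oxy]-2-vinylcyclopentyl]-3-methylbut-3-en-2-one | CC(=C)C(=O)C[C@]1(C)[C@@H](C=C)[C@H](O[Si](C)(C)C(C)(C)C)C[C@@H]1O[Si](C(C)C)(C(C)C)C(C)C | intermediate
9 | (2S)-1-[(1R,2R,3R,5S)-3-[(tert-butyldimethylsilyl)oxy]-1-methyl-5-[(triisopropylsilyl)oxy]-2-vinylcyclopentyl]-3-methylbut-3-en-2-ol | CC(=C)[C@@H](O)C[C@]1(C)[C@@H](C=C)[C@H](O[Si](C)(C)C(C)(C)C)C[C@@H]1O[Si](C(C)C)(C(C)C)C(C)C | intermediate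
10 | trans-fused cyclohexenol: cyclopentane C1–C5 fused to ring C1–C5–C6=C8–C9–C10; 1β-methyl, 5α-H, 8-methyl, 9α-OH, 2α-OTIPS, 4α-OTBS | CC1=C[C@H]2[C@H](O[Si](C)(C)C(C)(C)C)C[C@H](O[Si](C(C)C)(C(C)C)C(C)C)[C@]2(C)C[C@@H]1O | intermediate
11 | cyclopropylcarbinol: as 10 with a 6α,8α-methylene bridge (C7) in place of C6=C8; 8β-methyl, 9α-OH | C[C@@]12C[C@@H]1[C@H]3[C@H](O[Si](C)(C)C(C)(C)C)C[C@H](O[Si](C(C)C)(C(C)C)C(C)C)[C@]3(C)C[C@@H]2O | intermediate
12 | 4-hydroxybenzoic acid | OC(=O)c1ccc(O)cc1 | starting material
13 | tert-butyldimethylsilyl 4-[(tert-butyldimethylsilyl)oxy]benzoate | CC(C)(C)[Si](C)(C)OC(=O)c1ccc(O[Si](C)(C)C(C)(C)C)cc1 | intermediate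
14 | 4-[(tert-butyldimethylsilyl)oxy]benzoic acid | OC(=O)c1ccc(O[Si](C)(C)C(C)(C)C)cc1 | intermediate
15 | cyclopropylcarbinyl ester: 9α-O-[4-(tert-butyldimethylsilyloxy)benzoyl] derivative of 11 | C[C@@]12C[C@@H]1[C@H]3[C@H](O[Si](C)(C)C(C)(C)C)C[C@H](O[Si](C(C)C)(C(C)C)C(C)C)[C@]3(C)C[C@@H]2OC(=O)c4ccc(O[Si](C)(C)C(C)(C)C)cc4 | intermediate
16 | hydroazulene ester: trans-fused bicyclo[5.3.0]dec-8-ene, 1β,8-dimethyl, 5α-H, 2α-OTIPS, 4α-OTBS, 6α-yl 4-(tert-butyldimethylsilyloxy)benzoate | CC1=CC[C@]2(C)[C@@H]([C@@H](OC(=O)c3ccc(O[Si](C)(C)C(C)(C)C)cc3)C1)[C@H](O[Si](C)(C)C(C)(C)C)C[C@@H]2O[Si](C(C)C)(C(C)C)C(C)C | intermediate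
17 | 4α-alcohol: as 16 with free 4α-OH | CC1=CC[C@]2(C)[C@@H]([C@@H](OC(=O)c3ccc(O[Si](C)(C)C(C)(C)C)cc3)C1)[C@H](O)C[C@@H]2O[Si](C(C)C)(C(C)C)C(C)C | intermediate
18 | 4-ketone: as 16 with C4=O | CC1=CC[C@]2(C)[C@@H]([C@@H](OC(=O)c3ccc(O[Si](C)(C)C(C)(C)C)cc3)C1)C(=O)C[C@@H]2O[Si](C(C)C)(C(C)C)C(C)C | intermediate
19 | 2-O-triisopropylsilyl, phenol O-tert-butyldimethylsilyl derivative of the target | CC1=CC[C@]2(C)[C@@H]([C@@H](OC(=O)c3ccc(O[Si](C)(C)C(C)(C)C)cc3)C1)[C@](O)(C(C)C)C[C@@H]2O[Si](C(C)C)(C(C)C)C(C)C | intermediate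
20 | target | CC1=CC[C@]2(C)[C@@H]([C@@H](OC(=O)c3ccc(O)cc3)C1)[C@](O)(C(C)C)C[C@@H]2O | target

**Step count and risks**

Total steps: 16. Longest linear sequence: 15 (steps 1–9 and 11–16; step 10 is a one-step side branch).

Steps most likely to fail:

Step 12. The cation may lose a proton to give dienes, the aroate may return with cleavage of the external C7–C8 bond, or a silyl ether may be lost under the Lewis acid. The fallback uses the known acid-catalysed hydrolytic rearrangement of bicyclo[4.1.0]heptan-2-ols to cyclohept-3-enols and sets out from 11, before the acylation. Treatment of 11 with dilute HClO4 in aqueous dioxane at room temperature should give, with water as the nucleophile and the same inversion at C6, the ring-expanded 6α-alcohol F1. Steglich esterification of F1 with 14 (DCC, DMAP, CH2Cl2), where C6–OH is the only free hydroxyl, comes back to the route at 16.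

Step 3. Alkylation of the hindered magnesium enolate may be slow, which would allow proton transfer and β-elimination of the silyloxy group, or 1,2-addition may compete with conjugate addition. The fallback sets out from 3. Conjugate addition of vinylmagnesium bromide with CuBr·SMe2 (cat.) in the presence of TMSCl should give the isolable trimethylsilyl enol ether F2. F2 is then alkylated at C1 under neutral conditions by the carbamoylmethyl radical generated from 2-bromo-N-methoxy-N-methylacetamide (Ir(ppy)3 as photocatalyst, blue light, DMF); the radical should add anti to the vinyl group, and loss of the silyl group comes back to the route at 5.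

Step 15. The secondary alkyl organometallic may act as a base or hydride donor (enolisation towards C5 with β-elimination of the C6 aroate, or reduction of the ketone), or facial selectivity may be poor. The fallback sets out from 18. Addition of the 2-propenylcerium reagent (isopropenylmagnesium bromide, CeCl3, THF, −78 °C), which is less basic and has no β-hydrogen, should give the isopropenyl carbinol F3. Chemoselective hydrogenation of its 1,1-disubstituted double bond (H2, RhCl(PPh3)3, benzene) in the presence of the trisubstituted ring alkene comes back to the route at 19.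

Further compounds
F1 | step 12 | 6α-alcohol: trans-fused bicyclo[5.3.0]dec-8-ene, 1β,8-dimethyl, 5α-H, 2α-OTIPS, 4α-OTBS, 6α-OH | CC1=CC[C@]2(C)[C@@H]([C@@H](O)C1)[C@H](O[Si](C)(C)C(C)(C)C)C[C@@H]2O[Si](C(C)C)(C(C)C)C(C)C
F2 | step 3 | (3R,4R)-4-[(tert-butyldimethylsilyl)oxy]-2-methyl-1-[(trimethylsilyl)oxy]-3-vinylcyclopent-1-ene | C=C[C@H]1[C@H](O[Si](C)(C)C(C)(C)C)CC(O[Si](C)(C)C)=C1C
F3 | step 15 | isopropenyl carbinol: as 19 with a 4α-(prop-1-en-2-yl) group in place of the 4α-isopropyl group | CC1=CC[C@]2(C)[C@@H]([C@@H](OC(=O)c3ccc(O[Si](C)(C)C(C)(C)C)cc3)C1)[C@](O)(C(C)=C)C[C@@H]2O[Si](C(C)C)(C(C)C)C(C)C
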